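**Plan**

- Chain numbering: C1 is the oxane carbon carrying ring B (3,4-dihydroxy-5-methoxyphenyl), C3 the carbinol, C5 the oxane carbon carrying the C6–C7 tether to ring A (4-hydroxy-3-methoxyphenyl); the ring oxygen bridges C1 and C5.
- Enabling feature: without that oxygen, C1–C5 form a cyclopentane whose C3 carbinol is the stereocenter of (R)-4-silyloxycyclopent-2-enone and whose C1 is secondary and benzylic, so a Baeyer–Villiger oxidation of the C5 ketone can place the oxygen between C5 and C1.
- Retrosynthesis: remove silyl and benzyl groups; cut C5–C6 (acetylide onto the lactone carbonyl, C5–H from hydride); excise the ring oxygen (O–C5, O–C1) to reach a cis-2-aryl-4-silyloxycyclopentanone; cut C1–ring B (Suzuki–Miyaura) back to the α-iodinated enone.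
- Forward: the ring B boronic acid (three steps) is coupled to the iodoenone, the alkene is hydrogenated, the carbocycle is expanded to the six-membered lactone (the only ring made), the ring A acetylide is added at C5, then ionic reduction, hydrogenation and desilylation.
- Stereochemistry: C3 is bought; C1 is set by hydrogenation anti to the C3 silyloxy group and kept by migration with retention; C5 is set by axial hydride delivery to the cyclic oxocarbenium ion.

Key step: step 7

Remark: 4-(benzyloxy)-3-methoxybenzaldehyde (O-benzylvanillin) is assumed to be bought in place of vanillin. Hemiketal 17 is treated as an anomeric mixture in equilibrium with its open δ-hydroxy ynone, both of which give the same oxocarbenium ion in step 10.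
Abbreviations: TBS = tert-butyldimethylsilyl, TBSO = tert-butyldimethylsilyloxy. C1–C7 refer to the chain numbering above; locants inside names are those of the ring named.

**Route**

Step 1
Reactants: 1 5-bromo-2-hydroxy-3-methoxybenzaldehyde
Product: 3 5-bromo-3-methoxybenzene-1,2-diol, via aryl formate 2 (not isolated)
Conditions: 30% aq H2O2, NaOH, H2O/THF, 0 °C → rt, N2; then 1 M HCl
Reagents that add atoms: hydrogen peroxide OO
Why: Dakin oxidation, in which hydroperoxide adds to the ortho-hydroxy aldehyde, the aryl group migrates to oxygen and the formate 2 is saponified in the same pot, leaving the aryl bromide untouched.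

Step 2
Reactants: 3 5-bromo-3-methoxybenzene-1,2-diol
Product: 4 5-bromo-1,2-bis(TBSO)-3-methoxybenzene
Conditions: TBSCl, imidazole, DMF, rt
Reagents that add atoms: tert-butyldimethylsilyl chloride CC(C)(C)[Si](C)(C)Cl
Why: Imidazole-promoted silylation of both phenols is routine and masks the catechol against organolithium reagents, peracid and hydrogenation.

Step 3
Reactants: 4 5-bromo-1,2-bis(TBSO)-3-methoxybenzene
Product: 7 [3,4-bis(TBSO)-5-methoxyphenyl]boronic acid, via aryllithium 5 (not isolated), via lithium triisopropoxyborate 6 (not isolated)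
Conditions: n-BuLi, THF, −78 °C; B(OiPr)3, −78 °C → rt; 1 M HCl, 0 °C
Reagents that add atoms: triisopropyl borate CC(C)OB(OC(C)C)OC(C)C; water O
Why: Bromine–lithium exchange followed by borate trapping and mild hydrolysis is the standard boronic acid synthesis, and no silyloxy group sits ortho to the lithiated carbon, so no silyl shift to carbon is expected.

Step 4
Reactants: 8 (R)-4-(TBSO)cyclopent-2-en-1-one
Product: 9 (R)-4-(TBSO)-2-iodocyclopent-2-en-1-one
Conditions: I2, pyridine/CH2Cl2, 0 °C → rt
Reagents that add atoms: iodine II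
Why: α-Iodination of an enone by conjugate addition of pyridine, iodination of the enolate and elimination (Baylis–Hillman-type sequence) is established for 4-silyloxycyclopentenones and does not involve the C3 stereocenter.

Step 5
Reactants: 9 (R)-4-(TBSO)-2-iodocyclopent-2-en-1-one; 7 [3,4-bis(TBSO)-5-methoxyphenyl]boronic acid
Product: 10 (R)-2-[3,4-bis(TBSO)-5-methoxyphenyl]-4-(TBSO)cyclopent-2-en-1-one
Conditions: Pd(PhCN)2Cl2 (cat.), AsPh3, Ag2O, THF/H2O, rt
Reagents that add atoms: none
Why: Suzuki–Miyaura coupling of an α-iodoenone with an arylboronic acid under silver oxide activation runs at room temperature without carbonate base, which the silanol-eliminating enone and the aryl silyl ethers would not tolerate.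

Step 6
Reactants: 10 (R)-2-[3,4-bis(TBSO)-5-methoxyphenyl]-4-(TBSO)cyclopent-2-en-1-one
Product: 11 (2S,4S)-2-[3,4-bis(TBSO)-5-methoxyphenyl]-4-(TBSO)cyclopentan-1-one (cis)
Conditions: H2 (1 atm), 10% Pd/C, EtOAc, rt; filtered and used crude
Reagents that add atoms: none
Why: Heterogeneous syn-hydrogenation of the C1=C2 alkene from the face opposite the bulky allylic C3 silyloxy group should place the C1 aryl group cis to it, and the enolisable ketone is taken on at once to protect the new C1 center.

Step 7
Reactants: 11 (2S,4S)-2-[3,4-bis(TBSO)-5-methoxyphenyl]-4-(TBSO)cyclopentan-1-one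
Product: 13 (4S,6S)-6-[3,4-bis(TBSO)-5-methoxyphenyl]-4-(TBSO)oxan-2-one, via Criegee adduct 12 (not isolated)
Conditions: mCPBA, NaHCO3, CH2Cl2, 0 °C → rt
Reagents that add atoms: 3-chloroperoxybenzoic acid OOC(=O)c1cccc(Cl)c1
Why: Baeyer–Villiger oxidation: the peracid adds to the C5 ketone to give the Criegee adduct 12 (O–C5 bond), and C1 then shifts from C5 to the proximal peroxide oxygen antiperiplanar to the leaving 3-chlorobenzoate (O–C1 bond). The closest known reaction type is the peracid oxidation of 2-aryl- and 2-alkylcyclopentanones to 6-substituted oxan-2-ones. The six-membered lactone, which is the oxane ring of the target, arises by one-atom ring expansion of the five-membered carbocycle and not by cyclisation, so no other ring size can compete. No stereocenter is created, because the 1,2-shift proceeds with retention at C1 and C3 is a spectator, so the cis relation fixed in step 6 passes unchanged into 13. The step needs migration of C1 in preference to the C4 methylene, which is secured by C1 being secondary and benzylic to an electron-rich ring while C4 is primary and carries the inductively withdrawing β-silyloxy group. It also needs the ketone to react before ring B, which is secured by silylation of both phenols and by the bicarbonate buffer.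

Step 8
Reactants: 14 4-(benzyloxy)-3-methoxybenzaldehyde
Product: 15 1-(benzyloxy)-4-ethynyl-2-methoxybenzene
Conditions: dimethyl (1-diazo-2-oxopropyl)phosphonate, K2CO3, MeOH, rt
Reagents that add atoms: dimethyl (1-diazo-2-oxopropyl)phosphonate COP(=O)(OC)C(=[N+]=[N-])C(C)=O
Why: Seyferth–Gilbert homologation in the Ohira–Bestmann variant converts the aryl aldehyde into the terminal alkyne, and the benzyl ether, unlike an aryl silyl ether, tolerates K2CO3/MeOH.

Step 9
Reactants: 15 1-(benzyloxy)-4-ethynyl-2-methoxybenzene; 13 (4S,6S)-6-[3,4-bis(TBSO)-5-methoxyphenyl]-4-(TBSO)oxan-2-one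
Product: 17 hemiketal (4S,6S)-2-{[4-(benzyloxy)-3-methoxyphenyl]ethynyl}-6-[3,4-bis(TBSO)-5-methoxyphenyl]-4-(TBSO)oxan-2-ol, via lithium acetylide 16 (not isolated)
Conditions: n-BuLi, THF, −78 °C; then 13, −78 °C; AcOH quench; used crude
Reagents that add atoms: none
Why: Addition of a lithium acetylide to a δ-lactone (forming C5–C6) stops at the mono-adduct because the tetrahedral lithium alkoxide persists at −78 °C, and the weakly basic acetylide adds faster than it enolises the β-silyloxy lactone.

Step 10
Reactants: 17 hemiketal (4S,6S)-2-{[4-(benzyloxy)-3-methoxyphenyl]ethynyl}-6-[3,4-bis(TBSO)-5-methoxyphenyl]-4-(TBSO)oxan-2-ol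
Product: 18 (2R,4S,6S)-2-{[4-(benzyloxy)-3-methoxyphenyl]ethynyl}-6-[3,4-bis(TBSO)-5-methoxyphenyl]-4-(TBSO)oxane (all-cis)
Conditions: Et3SiH, BF3·OEt2, CH2Cl2/MeCN, −78 → −40 °C
Reagents that add atoms: none
Why: Ionic reduction of a hemiketal: BF3·OEt2 ionises the anomeric C–O bond and Et3SiH delivers hydride axially to the half-chair oxocarbenium ion that keeps the C1 aryl and C3 silyloxy groups pseudo-equatorial, so the alkynyl group at the new C5 center ends up equatorial and cis to both.

Step 11
Reactants: 18 (2R,4S,6S)-2-{[4-(benzyloxy)-3-methoxyphenyl]ethynyl}-6-[3,4-bis(TBSO)-5-methoxyphenyl]-4-(TBSO)oxane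
Product: 19 4-{2-[(2S,4R,6S)-6-[3,4-bis(TBSO)-5-methoxyphenyl]-4-(TBSO)oxan-2-yl]ethyl}-2-methoxyphenol (all-cis; the descriptors at C5 and C3 change by priority only)
Conditions: H2 (1 atm), 10% Pd/C, EtOAc/EtOH, rt
Reagents that add atoms: none
Why: Catalytic hydrogenation saturates the alkyne and hydrogenolyses the aryl benzyl ether in one operation, while the cyclic benzylic C1–O bond cleaves much more slowly than an O-benzyl phenol and no stereocenter is touched.

Step 12
Reactants: 19 4-{2-[(2S,4R,6S)-6-[3,4-bis(TBSO)-5-methoxyphenyl]-4-(TBSO)oxan-2-yl]ethyl}-2-methoxyphenol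
Product: 20 5-[(2S,4R,6S)-4-hydroxy-6-[2-(4-hydroxy-3-methoxyphenyl)ethyl]oxan-2-yl]-3-methoxybenzene-1,2-diol (target)
Conditions: TBAF, AcOH, THF, 0 °C → rt, argon
Reagents that add atoms: none
Why: Fluoride-mediated desilylation, driven by the Si–F bond, removes the two aryl and the one secondary alkyl silyl ether, and acetic acid buffering with exclusion of air keeps the freed catechol from oxidising.

**Compound list**

1 | 5-bromo-2-hydroxy-3-methoxybenzaldehyde | COc1cc(Br)cc(C=O)c1O | starting material
2 | 5-bromo-2-hydroxy-3-methoxyphenyl formate | COc1cc(Br)cc(OC=O)c1O | intermediate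
3 | 5-bromo-3-methoxybenzene-1,2-diol | COc1cc(Br)cc(O)c1O | intermediate
4 | 5-bromo-1,2-bis(TBSO)-3-methoxybenzene | COc1cc(Br)cc(O[Si](C)(C)C(C)(C)C)c1O[Si](C)(C)C(C)(C)C | intermediate
5 | [3,4-bis(TBSO)-5-methoxyphenyl]lithium | COc1cc([Li])cc(O[Si](C)(C)C(C)(C)C)c1O[Si](C)(C)C(C)(C)C | intermediate
6 | lithium [3,4-bis(TBSO)-5-methoxyphenyl]triisopropoxyborate | [Li+].COc1cc([B-](OC(C)C)(OC(C)C)OC(C)C)cc(O[Si](C)(C)C(C)(C)C)c1O[Si](C)(C)C(C)(C)C | intermediate
7 | [3,4-bis(TBSO)-5-methoxyphenyl]boronic acid | COc1cc(B(O)O)cc(O[Si](C)(C)C(C)(C)C)c1O[Si](C)(C)C(C)(C)C | intermediate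
8 | (R)-4-(TBSO)cyclopent-2-en-1-one | O=C1C[C@@H](O[Si](C)(C)C(C)(C)C)C=C1 | starting material
9 | (R)-4-(TBSO)-2-iodocyclopent-2-en-1-one | O=C1C[C@@H](O[Si](C)(C)C(C)(C)C)C=C1I | intermediate
10 | (R)-2-[3,4-bis(TBSO)-5-methoxyphenyl]-4-(TBSO)cyclopent-2-en-1-one | O=C1C[C@@H](O[Si](C)(C)C(C)(C)C)C=C1c2cc(O[Si](C)(C)C(C)(C)C)c(O[Si](C)(C)C(C)(C)C)c(OC)c2 | intermediate
11 | (2S,4S)-2-[3,4-bis(TBSO)-5-methoxyphenyl]-4-(TBSO)cyclopentan-1-one (cis) | O=C1C[C@@H](O[Si](C)(C)C(C)(C)C)C[C@H]1c2cc(O[Si](C)(C)C(C)(C)C)c(O[Si](C)(C)C(C)(C)C)c(OC)c2 | intermediate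
12 | Criegee adduct: (2S,4S)-2-[3,4-bis(TBSO)-5-methoxyphenyl]-1-hydroxy-4-(TBSO)cyclopentyl 3-chloroperoxybenzoate (both C1 epimers) | OC1(OOC(=O)c2cccc(Cl)c2)C[C@@H](O[Si](C)(C)C(C)(C)C)C[C@H]1c3cc(O[Si](C)(C)C(C)(C)C)c(O[Si](C)(C)C(C)(C)C)c(OC)c3 | intermediate
13 | (4S,6S)-6-[3,4-bis(TBSO)-5-methoxyphenyl]-4-(TBSO)oxan-2-one (cis) | O=C1C[C@@H](O[Si](C)(C)C(C)(C)C)C[C@@H](c2cc(O[Si](C)(C)C(C)(C)C)c(O[Si](C)(C)C(C)(C)C)c(OC)c2)O1 | intermediate
14 | 4-(benzyloxy)-3-methoxybenzaldehyde | COc1cc(C=O)ccc1OCc2ccccc2 | starting material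
15 | 1-(benzyloxy)-4-ethynyl-2-methoxybenzene | COc1cc(C#C)ccc1OCc2ccccc2 | intermediate
16 | lithium [4-(benzyloxy)-3-methoxyphenyl]acetylide | COc1cc(C#C[Li])ccc1OCc2ccccc2 | intermediate
17 | (4S,6S)-2-{[4-(benzyloxy)-3-methoxyphenyl]ethynyl}-6-[3,4-bis(TBSO)-5-methoxyphenyl]-4-(TBSO)oxan-2-ol (hemiketal, both anomers) | OC1(C#Cc2ccc(OCc3ccccc3)c(OC)c2)C[C@@H](O[Si](C)(C)C(C)(C)C)C[C@@H](c4cc(O[Si](C)(C)C(C)(C)C)c(O[Si](C)(C)C(C)(C)C)c(OC)c4)O1 | intermediate
18 | (2R,4S,6S)-2-{[4-(benzyloxy)-3-methoxyphenyl]ethynyl}-6-[3,4-bis(TBSO)-5-methoxyphenyl]-4-(TBSO)oxane (all-cis) | COc1cc(C#C[C@H]2C[C@@H](O[Si](C)(C)C(C)(C)C)C[C@@H](c3cc(O[Si](C)(C)C(C)(C)C)c(O[Si](C)(C)C(C)(C)C)c(OC)c3)O2)ccc1OCc4ccccc4 | intermediate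
19 | 4-{2-[(2S,4R,6S)-6-[3,4-bis(TBSO)-5-methoxyphenyl]-4-(TBSO)oxan-2-yl]ethyl}-2-methoxyphenol (all-cis) | COc1cc(CC[C@H]2C[C@@H](O[Si](C)(C)C(C)(C)C)C[C@@H](c3cc(O[Si](C)(C)C(C)(C)C)c(O[Si](C)(C)C(C)(C)C)c(OC)c3)O2)ccc1O | intermediate
20 | 5-[(2S,4R,6S)-4-hydroxy-6-[2-(4-hydroxy-3-methoxyphenyl)ethyl]oxan-2-yl]-3-methoxybenzene-1,2-diol (all-cis) | COc1cc(CC[C@H]2C[C@@H](O)C[C@@H](c3cc(O)c(O)c(OC)c3)O2)ccc1O | target

**Step count and risks**

Total step count: 12. Longest linear sequence: 10 steps (steps 1, 2, 3, 5, 6, 7, 9, 10, 11, 12, from 1 to 20).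

Steps most likely to fail:

1. Step 6. Hydrogen may be delivered with poor facial discrimination, the new C1 center may be lost by enolisation of the α-aryl ketone, or the allylic C3–O bond may undergo hydrogenolysis on the metal surface. The fallback sets out from 10 and replaces syn-hydrogenation by ionic conjugate reduction. [(Ph3P)CuH]6 in moist toluene/THF at room temperature should add hydride to C2 and give the monovalent copper enolate of the ketone F1. Water present then protonates F1 at C1 from the face remote from the C3 silyloxy group. C1 is thus set in a separate protonation event, no hydrogenolysis-active surface is present, and the sequence comes back to the route at 11.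

2. Step 10. The Lewis acid may ionise the benzylic C1–O bond of the ring B-substituted oxane (ring opening, loss of C1 configuration or over-reduction) in competition with the anomeric C–O bond, or hydride may arrive on the wrong face. The fallback sets out from 17 and avoids the strong Lewis acid. Dehydration with (CF3CO)2O and pyridine in CH2Cl2 at 0 °C should give the endocyclic enol ether (2S,4S)-6-{[4-(benzyloxy)-3-methoxyphenyl]ethynyl}-2-[3,4-bis(TBSO)-5-methoxyphenyl]-4-(TBSO)-3,4-dihydro-2H-pyran F2. Hydrogenation of F2 over 10% Pd/C in EtOAc/EtOH should add hydrogen to the C4=C5 enol ether from the face opposite the C3 silyloxy and C1 aryl groups, as in the hydrogenation of 1-substituted glycals to β-C-glycosides. The same operation saturates the alkyne and removes the benzyl group, so the sequence comes back to the route at 19.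

3. Step 7. Oxygen insertion into the cyclopentanone may be slow, and during a long exposure the peracid may attack the electron-rich ring B or the acid by-product may enolise C1. The fallback sets out from 11 and keeps the same bond changes but uses an aprotic insertion. Bis(trimethylsilyl) peroxide with catalytic TMSOTf in CH2Cl2 at −40 °C should convert the silyl-activated ketone into the bis-silyl perketal (2S,4S)-2-[3,4-bis(TBSO)-5-methoxyphenyl]-4-(TBSO)-1-(trimethylsilyloxy)-1-(trimethylsilylperoxy)cyclopentane F3. In F3 the same C1 should migrate with retention and loss of a disiloxane, with no peracid or carboxylic acid present, and the sequence comes back to the route at 13.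

**Further compounds**

F1 | step 6 | monovalent copper (4S)-2-[3,4-bis(TBSO)-5-methoxyphenyl]-4-(TBSO)cyclopent-1-en-1-olate (phosphine ligands not shown) | [Cu]OC1=C(c2cc(O[Si](C)(C)C(C)(C)C)c(O[Si](C)(C)C(C)(C)C)c(OC)c2)C[C@H](O[Si](C)(C)C(C)(C)C)C1
F2 | step 10 | (2S,4S)-6-{[4-(benzyloxy)-3-methoxyphenyl]ethynyl}-2-[3,4-bis(TBSO)-5-methoxyphenyl]-4-(TBSO)-3,4-dihydro-2H-pyran | COc1cc(C#CC2=C[C@@H](O[Si](C)(C)C(C)(C)C)C[C@@H](c3cc(O[Si](C)(C)C(C)(C)C)c(O[Si](C)(C)C(C)(C)C)c(OC)c3)O2)ccc1OCc4ccccc4
F3 | step 7 | (2S,4S)-2-[3,4-bis(TBSO)-5-methoxyphenyl]-4-(TBSO)-1-(trimethylsilyloxy)-1-(trimethylsilylperoxy)cyclopentane (both C1 epimers) | C[Si](C)(C)OC1(OO[Si](C)(C)C)C[C@@H](O[Si](C)(C)C(C)(C)C)C[C@H]1c2cc(O[Si](C)(C)C(C)(C)C)c(O[Si](C)(C)C(C)(C)C)c(OC)c2
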